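## Retrosynthetic overview

1. The ten benzyl ethers come off last. Before that, the upper C4–middle C8 bond is made by Friedel–Crafts coupling of a flavan-4-yl cation with a benzylated epiafzelechin dimer; the dimer's own C4–C8 bond comes from a C4-oxidised monomer and a second molecule of the same monomer.
2. That monomer (tetra-O-benzyl-epiafzelechin 22) serves as middle and lower unit. Its ring C is annulated onto ring A in one operation: the aryne of ring A (triple bond C4a≡C8a) takes up the alkoxide oxygen O1 at C8a and the chain carbon C4 at C4a.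
3. Enabling feature: the C5 oxygen of ring A, the benzyloxy group directly next to C4a. It polarises the C4a≡C8a bond so that O1 enters at the remote carbon C8a and the carbanion arises at C4a; the primary chloride on C4 of the O1–C2–C3–C4 chain then closes ring C (6-exo-tet).
4. C2 and C3 of both epiafzelechin units are set beforehand by an Evans syn glycolate aldol; C2 of the upper unit by asymmetric conjugate arylation of a chromone.
5. Ring order: ring A (bought) → ring C of the monomer (key step) → middle–lower interflavan bond → upper–middle interflavan bond.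

Key step: step 8

Assumption (chemistry): flavan numbering is used (O1, C2, C3, C4, C4a, C5–C8, C8a; ring A = benzo ring, ring C = pyran ring, ring B = 2-aryl group). The three flavan units are called upper (7,4'-dihydroxyflavan), middle and lower. Compounds 1, 2, 4, 11, 27 and 29 are taken as purchasable.

## Route

Step 1
Reactants: 1 (S)-4-benzyl-1,3-oxazolidin-2-one; 2 (benzyloxy)acetyl chloride
Product: 3 (S)-4-benzyl-3-[(benzyloxy)acetyl]-1,3-oxazolidin-2-one
Conditions: Et3N, DMAP (cat.), CH2Cl2, 0 °C → rt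
Reagents that add atoms: none
Why: N-acylation of the oxazolidinone by the acid chloride under nucleophilic catalysis; no stereocentre is touched.

Step 2
Reactants: 3 (S)-4-benzyl-3-[(benzyloxy)acetyl]-1,3-oxazolidin-2-one; 4 4-(benzyloxy)benzaldehyde
Product: 7 (S)-4-benzyl-3-{(2S,3R)-2-(benzyloxy)-3-[4-(benzyloxy)phenyl]-3-hydroxypropanoyl}-1,3-oxazolidin-2-one, via Z-boron enolate 5 (not isolated), via boron aldolate 6 (not isolated)
Conditions: Bu2BOTf, Et3N, CH2Cl2, −78 → 0 °C; then 4, −78 → 0 °C; then pH 7 buffer, MeOH, H2O2, 0 °C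
Reagents that add atoms: none
Why: Evans syn glycolate aldol reaction: the Z-boron enolate should react through a Zimmerman–Traxler chair on the face away from the 4-benzyl group, setting the (2S,3R) syn pair that becomes C3 and C2 of the flavan.

Step 3
Reactants: 7 aldol adduct
Product: 8 (1R,2R)-2-(benzyloxy)-1-[4-(benzyloxy)phenyl]propane-1,3-diol
Conditions: LiBH4, MeOH (1 equiv), THF, 0 °C
Reagents that add atoms: none
Why: Reductive removal of the auxiliary: hydride attacks the exocyclic imide carbonyl and takes it to the primary alcohol; both stereocentres are untouched.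

Step 4
Reactants: 8 (1R,2R)-2-(benzyloxy)-1-[4-(benzyloxy)phenyl]propane-1,3-diol
Product: 10 (1R,2S)-2-(benzyloxy)-1-[4-(benzyloxy)phenyl]-3-chloropropan-1-ol, via primary tosylate 9 (not isolated)
Conditions: TsCl, Et3N, Me3N·HCl (cat.), CH2Cl2, 0 °C; then LiCl, DMF, 50 °C
Reagents that add atoms: lithium chloride, [Li+].[Cl-]
Why: Sulfonylation should discriminate the primary from the hindered secondary benzylic hydroxyl, and Finkelstein-type SN2 displacement by chloride at the primary carbon follows; no stereocentre is touched (the descriptor at C2 changes only by priority).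

Step 5
Reactants: 11 3,5-bis(benzyloxy)phenol
Product: 12 3,5-bis(benzyloxy)phenyl isopropylcarbamate
Conditions: i-PrNCO, Et3N (cat.), CH2Cl2, rt
Reagents that add atoms: isopropyl isocyanate, CC(C)N=C=O
Why: Base-catalysed addition of the phenol to the isocyanate installs the carbamate that serves as directing group.

Step 6
Reactants: 12 3,5-bis(benzyloxy)phenyl isopropylcarbamate
Product: 16 3,5-bis(benzyloxy)-2-(trimethylsilyl)phenyl isopropylcarbamate, via N-silyl carbamate 13 (not isolated), via aryllithium 14 (not isolated), via N-silyl C-silyl carbamate 15 (not isolated)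
Conditions: TBSOTf, TMEDA, Et2O, 0 °C → rt; then n-BuLi, TMEDA, −78 °C; then TMSCl, −78 °C → rt; aq. NaHSO4
Reagents that add atoms: chlorotrimethylsilane, C[Si](C)(C)Cl
Why: Directed ortho-metalation: the carbamate, N-silylated in the flask, should direct lithiation to the position flanked by the carbamate and a benzyloxy group (C2 and C6 are equivalent), the aryllithium is silylated, and the N–Si bond is lost on acidic work-up.

Step 7
Reactants: 16 3,5-bis(benzyloxy)-2-(trimethylsilyl)phenyl isopropylcarbamate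
Product: 18 3,5-bis(benzyloxy)-2-(trimethylsilyl)phenyl trifluoromethanesulfonate, via silyl phenol 17 (not isolated)
Conditions: DBU, Et2NH, MeCN, 40 °C; then PhNTf2, rt
Reagents that add atoms: N-phenylbis(trifluoromethanesulfonimide), O=S(=O)(N(c1ccccc1)S(=O)(=O)C(F)(F)F)C(F)(F)F
Why: E1cB cleavage of the N-monosubstituted carbamate (the isocyanate is trapped by Et2NH) frees the phenoxide, which is triflated in the same flask to the ortho-silylaryl triflate aryne precursor.

Step 8
Reactants: 10 (1R,2S)-2-(benzyloxy)-1-[4-(benzyloxy)phenyl]-3-chloropropan-1-ol; 18 3,5-bis(benzyloxy)-2-(trimethylsilyl)phenyl trifluoromethanesulfonate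
Product: 22 (2R,3R)-3,5,7-tris(benzyloxy)-2-[4-(benzyloxy)phenyl]chromane (3,5,7,4'-tetra-O-benzyl-epiafzelechin), via sodium alkoxide 19 (not isolated), via 3,5-bis(benzyloxy)benzyne 20 (not isolated), via aryl anion 21 (not isolated)
Conditions: 10 (1.3 equiv), NaH (1.25 equiv), THF, 0 °C; then 18 (1.0 equiv), CsF (3 equiv), 18-crown-6 (3 equiv), THF, 0 °C → rt
Reagents that add atoms: none
Why: Proposed new method: fluoride removes the silyl group of 18 and triflate leaves to give aryne 20; alkoxide 19 adds to it, and the aryl anion 21 so formed displaces the primary chloride intramolecularly, so that O1–C8a and C4–C4a are made in one flask operation. The closest known reaction types are the fluoride-triggered aryne annulations in which an oxygen nucleophile adds and the aryl anion is caught by a tethered electrophile (salicylates to xanthones, ortho-hydroxychalcones to xanthenes), and the Parham cycloalkylation of aryllithiums carrying ω-haloalkyl chains. Ring C closes in the 6-exo-tet mode after the intermolecular C–O bond formation; a five-membered alternative does not exist because C3 carries a benzyl ether and no leaving group. No new stereocentre is formed: C2 and C3 come from 10, the C2–O bond is never broken (the alkoxide oxygen becomes O1 with retention) and C4 is a methylene. The selectivity needed is the orientation of addition to the unsymmetrical aryne, and it is secured by the benzyloxy group at C5 next to the triple bond: its inductive pull and the resulting distortion of the aryne make the remote carbon (C8a) the electrophilic one and place the carbanion at C4a, exactly where C4 must bond. The chloride (not a bromide or sulfonate) is chosen so that 19 should not close to an oxetane before the aryne appears, and NaH leaves no proton donor in the flask that could quench 21.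

Step 9
Reactants: 22 tetra-O-benzyl-epiafzelechin
Product: 24 2-{[(2R,3R,4S)-3,5,7-tris(benzyloxy)-2-[4-(benzyloxy)phenyl]chroman-4-yl]oxy}ethanol (4β ether; 3,4-trans), via C4 cation hydroquinonate ion pair 23 (not isolated)
Conditions: DDQ (2 equiv), HOCH2CH2OH (10 equiv), CH2Cl2, rt
Reagents that add atoms: ethylene glycol, OCCO
Why: Benzylic oxidation by DDQ: hydride abstraction from C4 (activated by the 5,7-dioxygenated ring A) gives the C4 cation paired with the hydroquinone monoanion of the reduced oxidant, and the glycol captures it on the face anti to the 3-benzyloxy group, which should give the 3,4-trans ether.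

Step 10
Reactants: 24 4β-(2-hydroxyethoxy) ether; 22 tetra-O-benzyl-epiafzelechin
Product: 26 tetra-O-benzyl-epiafzelechin-(4β→8)-tetra-O-benzyl-epiafzelechin (middle–lower dimer; aryl group at C4 trans to the 3-benzyloxy and 2-aryl groups), via C4 cation triflate ion pair 25 (not isolated)
Conditions: 22 (4 equiv), TMSOTf (0.2 equiv), CH2Cl2, −78 → −40 °C
Reagents that add atoms: none
Why: Lewis-acid-promoted Friedel–Crafts coupling of proanthocyanidin synthesis: TMSOTf ionises the glycol ether to the C4 cation as its triflate ion pair, which should be attacked by C8 of 22 (the ring A position between O1 and the 7-benzyloxy group; the excess suppresses oligomerisation) from the face anti to the 3-benzyloxy and 2-aryl groups, setting the middle C4 as 4β.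

Step 11
Reactants: 27 7-hydroxy-4H-chromen-4-one
Product: 28 7-(benzyloxy)-4H-chromen-4-one
Conditions: BnBr, K2CO3, DMF, rt
Reagents that add atoms: benzyl bromide, BrCc1ccccc1
Why: Williamson benzylation of the acidic phenol.

Step 12
Reactants: 28 7-(benzyloxy)-4H-chromen-4-one; 29 [4-(benzyloxy)phenyl]boronic acid
Product: 30 (2S)-7-(benzyloxy)-2-[4-(benzyloxy)phenyl]chroman-4-one
Conditions: Pd(OCOCF3)2 (5 mol %), (R)-t-BuPyOx [(R)-4-tert-butyl-2-(pyridin-2-yl)-4,5-dihydrooxazole] (6 mol %), NH4PF6 (30 mol %), H2O (5 equiv), ClCH2CH2Cl, 60 °C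
Reagents that add atoms: none
Why: Palladium-catalysed asymmetric conjugate addition of an arylboronic acid to a chromone (aryl–palladium insertion into C2=C3, protonation of the palladium enolate by water); the tert-butyl group of the ligand selects the face, and the (R)-ligand is chosen as the mirror image of the (S)-ligand, which gives (R)-β-aryl ketones, so that C2 should be (S).

Step 13
Reactants: 30 (2S)-7-(benzyloxy)-2-[4-(benzyloxy)phenyl]chroman-4-one
Product: 31 (2S,4S)-7-(benzyloxy)-2-[4-(benzyloxy)phenyl]chroman-4-ol (2,4-cis)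
Conditions: NaBH4, MeOH/THF, 0 °C
Reagents that add atoms: none
Why: Hydride should add along the axial direction of the half-chair with equatorial 2-aryl group and give mainly the 2,4-cis alcohol; the configuration at C4 is lost in step 14 and does not matter.

Step 14
Reactants: 31 (2S,4S)-flavan-4-ol; 26 middle–lower dimer
Product: 33 deca-O-benzyl trimer, (2S)-7,4'-di-O-benzylflavan-(4β→8)-tetra-O-benzyl-epiafzelechin-(4β→8)-tetra-O-benzyl-epiafzelechin (upper unit 2,4-trans), via flavan-4-yl cation 32 (not isolated)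
Conditions: 26 (1.5 equiv), BF3·OEt2 (0.2 equiv), 4 Å MS, CH2Cl2, −40 → 0 °C
Reagents that add atoms: none
Why: Acid-promoted Friedel–Crafts alkylation of the flavan-4-ol type: the cation (stabilised by O1 and the 7-benzyloxy group) should be attacked by C8 of the middle unit of 26, the most nucleophilic free ring A position as in proanthocyanidin chain extension, along the axial trajectory anti to the pseudo-axial hydrogen at C3 of the half-chair with equatorial 2-aryl group, which should give the 2,4-trans (4β) product.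

Step 15
Reactants: 33 deca-O-benzyl trimer
Product: 34 (2S)-7,4'-dihydroxyflavan-(4β→8)-epiafzelechin-(4β→8)-epiafzelechin (CNP0257624.1)
Conditions: H2 (1 atm), Pd(OH)2/C, THF/MeOH/H2O, rt
Reagents that add atoms: none
Why: Hydrogenolysis of all ten benzyl ethers under neutral conditions, which the interflavan bonds and the cyclic benzylic ethers should survive.

## Compound list

1 | (S)-4-benzyl-1,3-oxazolidin-2-one | O=C1N[C@@H](Cc2ccccc2)CO1 | starting material
2 | (benzyloxy)acetyl chloride | O=C(Cl)COCc1ccccc1 | starting material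
3 | (S)-4-benzyl-3-[(benzyloxy)acetyl]-1,3-oxazolidin-2-one | O=C(COCc1ccccc1)N1[C@@H](Cc2ccccc2)COC1=O | intermediate
4 | 4-(benzyloxy)benzaldehyde | O=Cc1ccc(OCc2ccccc2)cc1 | starting material
5 | Z-dibutylboron enolate of 3 | CCCCB(CCCC)O/C(=C\OCc1ccccc1)N1[C@@H](Cc2ccccc2)COC1=O | intermediate (not isolated)
6 | dibutylboron aldolate of 7 | CCCCB(CCCC)O[C@H](c1ccc(OCc2ccccc2)cc1)[C@H](OCc1ccccc1)C(=O)N1[C@@H](Cc2ccccc2)COC1=O | intermediate (not isolated)
7 | (S)-4-benzyl-3-{(2S,3R)-2-(benzyloxy)-3-[4-(benzyloxy)phenyl]-3-hydroxypropanoyl}-1,3-oxazolidin-2-one | O[C@H](c1ccc(OCc2ccccc2)cc1)[C@H](OCc1ccccc1)C(=O)N1[C@@H](Cc2ccccc2)COC1=O | intermediate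
8 | (1R,2R)-2-(benzyloxy)-1-[4-(benzyloxy)phenyl]propane-1,3-diol | O[C@H](c1ccc(OCc2ccccc2)cc1)[C@H](OCc1ccccc1)CO | intermediate
9 | (2R,3R)-2-(benzyloxy)-3-[4-(benzyloxy)phenyl]-3-hydroxypropyl 4-methylbenzenesulfonate | O[C@H](c1ccc(OCc2ccccc2)cc1)[C@H](OCc1ccccc1)COS(=O)(=O)c1ccc(C)cc1 | intermediate (not isolated)
10 | (1R,2S)-2-(benzyloxy)-1-[4-(benzyloxy)phenyl]-3-chloropropan-1-ol | O[C@H](c1ccc(OCc2ccccc2)cc1)[C@H](OCc1ccccc1)CCl | intermediate
11 | 3,5-bis(benzyloxy)phenol | Oc1cc(OCc2ccccc2)cc(OCc2ccccc2)c1 | starting material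
12 | 3,5-bis(benzyloxy)phenyl isopropylcarbamate | CC(C)NC(=O)Oc1cc(OCc2ccccc2)cc(OCc2ccccc2)c1 | intermediate
13 | 3,5-bis(benzyloxy)phenyl N-(tert-butyldimethylsilyl)-N-isopropylcarbamate | CC(C)N([Si](C)(C)C(C)(C)C)C(=O)Oc1cc(OCc2ccccc2)cc(OCc2ccccc2)c1 | intermediate (not isolated)
14 | 2-lithio derivative of 13 | CC(C)N([Si](C)(C)C(C)(C)C)C(=O)Oc1cc(OCc2ccccc2)cc(OCc2ccccc2)c1[Li] | intermediate (not isolated)
15 | 2-(trimethylsilyl) derivative of 13 | CC(C)N([Si](C)(C)C(C)(C)C)C(=O)Oc1cc(OCc2ccccc2)cc(OCc2ccccc2)c1[Si](C)(C)C | intermediate (not isolated)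
16 | 3,5-bis(benzyloxy)-2-(trimethylsilyl)phenyl isopropylcarbamate | CC(C)NC(=O)Oc1cc(OCc2ccccc2)cc(OCc2ccccc2)c1[Si](C)(C)C | intermediate
17 | 3,5-bis(benzyloxy)-2-(trimethylsilyl)phenol | Oc1cc(OCc2ccccc2)cc(OCc2ccccc2)c1[Si](C)(C)C | intermediate (not isolated)
18 | 3,5-bis(benzyloxy)-2-(trimethylsilyl)phenyl trifluoromethanesulfonate | C[Si](C)(C)c1c(OS(=O)(=O)C(F)(F)F)cc(OCc2ccccc2)cc1OCc1ccccc1 | intermediate
19 | sodium alkoxide of 10 | [Na+].[O-][C@H](c1ccc(OCc2ccccc2)cc1)[C@H](OCc1ccccc1)CCl | intermediate (not isolated)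
20 | 3,5-bis(benzyloxy)benzyne | C1#CC(OCc2ccccc2)=CC(OCc2ccccc2)=C1 | intermediate (not isolated)
21 | sodium 2-aryloxy-4,6-bis(benzyloxy)phenide (aryl anion at the future C4a, chloroalkyl ether at the future C8a) | [Na+].[c-]1c(O[C@H](c2ccc(OCc3ccccc3)cc2)[C@H](OCc2ccccc2)CCl)cc(OCc2ccccc2)cc1OCc1ccccc1 | intermediate (not isolated)
22 | (2R,3R)-3,5,7-tris(benzyloxy)-2-[4-(benzyloxy)phenyl]chromane (3,5,7,4'-tetra-O-benzyl-epiafzelechin) | c1c(OCc3ccccc3)cc(OCc3ccccc3)c2c1O[C@H](c1ccc(OCc3ccccc3)cc1)[C@H](OCc1ccccc1)C2 | intermediate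
23 | C4 benzylic cation of 22 as its 2,3-dichloro-5,6-dicyano-4-hydroxyphenolate ion pair (formed by hydride transfer to DDQ) | c1c(OCc3ccccc3)cc(OCc3ccccc3)c2c1O[C@H](c1ccc(OCc3ccccc3)cc1)[C@H](OCc1ccccc1)[CH+]2.[O-]c1c(Cl)c(Cl)c(O)c(C#N)c1C#N | intermediate (not isolated)
24 | 2-{[(2R,3R,4S)-3,5,7-tris(benzyloxy)-2-[4-(benzyloxy)phenyl]chroman-4-yl]oxy}ethanol (4β ether) | c1c(OCc3ccccc3)cc(OCc3ccccc3)c2c1O[C@H](c1ccc(OCc3ccccc3)cc1)[C@H](OCc1ccccc1)[C@H]2OCCO | intermediate
25 | C4 benzylic cation of 22 as its trifluoromethanesulfonate ion pair (formed by ionisation of 24) | c1c(OCc3ccccc3)cc(OCc3ccccc3)c2c1O[C@H](c1ccc(OCc3ccccc3)cc1)[C@H](OCc1ccccc1)[CH+]2.[O-]S(=O)(=O)C(F)(F)F | intermediate (not isolated)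
26 | tetra-O-benzyl-epiafzelechin-(4β→8)-tetra-O-benzyl-epiafzelechin (middle–lower dimer) | c1c(OCc3ccccc3)cc(OCc3ccccc3)c2c1O[C@H](c1ccc(OCc3ccccc3)cc1)[C@H](OCc1ccccc1)[C@H]2c1c(OCc3ccccc3)cc(OCc3ccccc3)c2c1O[C@H](c1ccc(OCc3ccccc3)cc1)[C@H](OCc1ccccc1)C2 | intermediate
27 | 7-hydroxy-4H-chromen-4-one | O=c1ccoc2cc(O)ccc12 | starting material
28 | 7-(benzyloxy)-4H-chromen-4-one | O=c1ccoc2cc(OCc3ccccc3)ccc12 | intermediate
29 | [4-(benzyloxy)phenyl]boronic acid | OB(O)c1ccc(OCc2ccccc2)cc1 | starting material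
30 | (2S)-7-(benzyloxy)-2-[4-(benzyloxy)phenyl]chroman-4-one | O=C1C[C@@H](c2ccc(OCc3ccccc3)cc2)Oc2cc(OCc3ccccc3)ccc12 | intermediate
31 | (2S,4S)-7-(benzyloxy)-2-[4-(benzyloxy)phenyl]chroman-4-ol (2,4-cis) | O[C@H]1C[C@@H](c2ccc(OCc3ccccc3)cc2)Oc2cc(OCc3ccccc3)ccc12 | intermediate
32 | (2S)-7-(benzyloxy)-2-[4-(benzyloxy)phenyl]chroman-4-yl cation | [CH+]1C[C@@H](c2ccc(OCc3ccccc3)cc2)Oc2cc(OCc3ccccc3)ccc12 | intermediate (not isolated)
33 | deca-O-benzyl trimer: (2S)-7,4'-di-O-benzylflavan-(4β→8)-tetra-O-benzyl-epiafzelechin-(4β→8)-tetra-O-benzyl-epiafzelechin | c1ccccc1COc1ccc([C@@H]2C[C@@H](c3c(OCc5ccccc5)cc(OCc5ccccc5)c4c3O[C@H](c3ccc(OCc5ccccc5)cc3)[C@H](OCc5ccccc5)[C@H]4c3c(OCc5ccccc5)cc(OCc5ccccc5)c4c3O[C@H](c3ccc(OCc5ccccc5)cc3)[C@H](OCc5ccccc5)C4)c3ccc(OCc5ccccc5)cc3O2)cc1 | intermediate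
34 | (2S)-7,4'-dihydroxyflavan-(4β→8)-epiafzelechin-(4β→8)-epiafzelechin (CNP0257624.1) | Oc1ccc([C@@H]2C[C@@H](c3c(O)cc(O)c4c3O[C@H](c3ccc(O)cc3)[C@H](O)[C@H]4c3c(O)cc(O)c4c3O[C@H](c3ccc(O)cc3)[C@H](O)C4)c3ccc(O)cc3O2)cc1 | target

## Step count and risks

Total step count: 15. Longest linear sequence: 9 steps (steps 1, 2, 3, 4, 8, 9, 10, 14, 15).

Steps most likely to fail:

**Step 8 (Proposed new method).** What may go wrong: the aryl anion is quenched by a proton (traces of free alcohol, C–H bonds of the chain or of the neighbouring benzyl ether) before it closes ring C, or the alkoxide alkylates itself before the aryne is present, so that only the C–O bond or neither bond is formed.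
Fallback (sets out from aldehyde 4 and phenol 11, returns at 22): ring C is closed in two known stages, ether first and C4–C4a second, by electrophilic instead of anionic arylation. Addition of CH2=CHMgBr to 4 would give racemic 1-[4-(benzyloxy)phenyl]prop-2-en-1-ol F1. Sharpless kinetic resolution (Ti(OiPr)4, L-(+)-DIPT, t-BuOOH, 4 Å MS, CH2Cl2, −20 °C) should convert the fast-reacting enantiomer into the erythro epoxy alcohol (S)-[4-(benzyloxy)phenyl][(R)-oxiran-2-yl]methanol F2. Mitsunobu etherification with 11 (PPh3, DIAD, THF) inverts the carbinol carbon and should give 1,3-bis(benzyloxy)-5-{(R)-[4-(benzyloxy)phenyl][(R)-oxiran-2-yl]methoxy}benzene F3. AuCl3/AgOTf-catalysed 6-endo epoxide–arene cyclisation (intramolecular Friedel–Crafts alkylation at the terminal epoxide carbon; the two ortho positions of the ether ring are equivalent) should close ring C to 5,7,4'-tri-O-benzyl-epiafzelechin F4, and O-benzylation (NaH, BnBr, DMF) leads back to 22.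

**Step 14.** What may go wrong: the flavan-4-yl cation, which has no substituent at C3, attacks one of the C6 positions of the dimer or alkylates twice, or adds with poor facial selectivity (2,4-cis isomer).
Fallback (sets out from 31 and monomer 22, returns at 33): the chain is assembled in the opposite order, so that the cation meets a nucleophile with a single reactive ring. Coupling of 31 with a large excess of 22 (BF3·OEt2, CH2Cl2, −40 °C) should give the upper–middle dimer (2S)-7,4'-di-O-benzylflavan-(4β→8)-tetra-O-benzyl-epiafzelechin F5. Oxidation at the only methylene C4 (DDQ, HOCH2CH2OH, CH2Cl2) should give its 4β-(2-hydroxyethoxy) ether F6, and TMSOTf-promoted coupling of F6 with excess 22 at −78 °C should give 33.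

**Step 12.** What may go wrong: insufficient facial discrimination or slow insertion with the electron-rich 7-alkoxychromone, giving material of low enantiomeric purity.
Fallback (sets out from 28 and 29, returns at 31): the arylation is run with an achiral catalyst (Pd(OCOCF3)2, 2,2'-bipyridine, aqueous conditions) to give racemic 7-(benzyloxy)-2-[4-(benzyloxy)phenyl]chroman-4-one F7, and the enantiomers are separated at the reduction stage. Asymmetric transfer hydrogenation with RuCl(p-cymene)[(S,S)-TsDPEN] and HCO2H/Et3N should reduce the matched (2S)-ketone to the cis alcohol 31 and leave the (2R)-ketone F8, which is removed by chromatography.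

## Further compounds

F1 | step 8 | racemic 1-[4-(benzyloxy)phenyl]prop-2-en-1-ol | C=CC(O)c1ccc(OCc2ccccc2)cc1
F2 | step 8 | (S)-[4-(benzyloxy)phenyl][(R)-oxiran-2-yl]methanol | O[C@@H](c1ccc(OCc2ccccc2)cc1)[C@H]1CO1
F3 | step 8 | 1,3-bis(benzyloxy)-5-{(R)-[4-(benzyloxy)phenyl][(R)-oxiran-2-yl]methoxy}benzene | O([C@H](c1ccc(OCc2ccccc2)cc1)[C@H]1CO1)c1cc(OCc2ccccc2)cc(OCc2ccccc2)c1
F4 | step 8 | (2R,3R)-5,7-bis(benzyloxy)-2-[4-(benzyloxy)phenyl]chroman-3-ol (5,7,4'-tri-O-benzyl-epiafzelechin) | c1c(OCc3ccccc3)cc(OCc3ccccc3)c2c1O[C@H](c1ccc(OCc3ccccc3)cc1)[C@H](O)C2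
F5 | step 14 | (2S)-7,4'-di-O-benzylflavan-(4β→8)-tetra-O-benzyl-epiafzelechin | c1ccccc1COc1ccc([C@@H]2C[C@@H](c3c(OCc5ccccc5)cc(OCc5ccccc5)c4c3O[C@H](c3ccc(OCc5ccccc5)cc3)[C@H](OCc5ccccc5)C4)c3ccc(OCc5ccccc5)cc3O2)cc1
F6 | step 14 | 4β-(2-hydroxyethoxy) ether of F5 (at C4 of the epiafzelechin unit) | c1ccccc1COc1ccc([C@@H]2C[C@@H](c3c(OCc5ccccc5)cc(OCc5ccccc5)c4c3O[C@H](c3ccc(OCc5ccccc5)cc3)[C@H](OCc5ccccc5)[C@H]4OCCO)c3ccc(OCc5ccccc5)cc3O2)cc1
F7 | step 12 | racemic 7-(benzyloxy)-2-[4-(benzyloxy)phenyl]chroman-4-one | O=C1CC(c2ccc(OCc3ccccc3)cc2)Oc2cc(OCc3ccccc3)ccc12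
F8 | step 12 | (2R)-7-(benzyloxy)-2-[4-(benzyloxy)phenyl]chroman-4-one | O=C1C[C@H](c2ccc(OCc3ccccc3)cc2)Oc2cc(OCc3ccccc3)ccc12
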